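**Retrosynthetic overview**

1. The free phenol oxygen at ring C5 goes in last, by iridium-catalysed C–H borylation/oxidation of a 1,3-disubstituted benzene whose only phenol is already acetylated. The two ring oxygens are therefore never equivalent and no statistical monoacetylation is needed.
2. The C2–C3 bond of the tetradecyl chain and the C2 stereocentre come from one four-component nickel hydride coupling of (3-acetoxyphenyl)acetaldehyde, acetyl bromide, 1-dodecene and a hydrosilane.
3. Enabling feature: C2 is a secondary carbinol carbon flanked by two CH2 groups (benzylic C1 on the benzene ring, C3 of an unbranched chain). Its oxygen can carry an acyl group, which makes C2 the carbonyl carbon of an arylacetaldehyde and supplies an ester C=O that binds nickel; C3–C14 is exactly a terminal alkene plus one hydride.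
4. Rings: the benzene ring is bought with 2-(3-hydroxyphenyl)ethanol; no ring is formed in the route.

Key step: step 3

Remark: the target is the 2S alcohol (OH > CH2Ar > CH2-alkyl > H). The nickel ligand is written L* because which enantiomer gives the 2S ester is to be assigned on a trial run (Mosher esters of the diol from step 4); that enantiomer is then used.

**Step 1**
Reactants: 1 2-(3-hydroxyphenyl)ethanol
Product: 2 3-(2-hydroxyethyl)phenyl acetate
Conditions: Ac2O (1.05 equiv), aq NaOH (1.05 equiv), THF/H2O, 0 °C
Reagents that add atoms: acetic anhydride, CC(=O)OC(C)=O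
Why: Schotten–Baumann acetylation in aqueous base acylates the phenoxide far faster than the neutral primary alcohol, so only the phenol should be esterified.

**Step 2**
Reactants: 2 3-(2-hydroxyethyl)phenyl acetate
Product: 3 3-(2-oxoethyl)phenyl acetate, i.e. (3-acetoxyphenyl)acetaldehyde
Conditions: Dess–Martin periodinane (1.2 equiv), CH2Cl2, 0 °C to rt; aq NaHCO3/Na2S2O3 work-up; used at once
Reagents that add atoms: none
Why: Dess–Martin oxidation takes the primary alcohol to the aldehyde under neutral, non-aqueous conditions that the aryl acetate and the enolisable arylacetaldehyde should tolerate.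

**Step 3**
Reactants: 3 3-(2-oxoethyl)phenyl acetate; 4 1-dodecene
Product: 6 (2S)-1-(3-acetoxyphenyl)tetradecan-2-yl acetate, via racemic 1-bromoalkyl acetate 5 (not isolated)
Conditions: AcBr (1.05 equiv), CH2Cl2, 0 °C to rt, then evaporate; NiBr2·DME (10 mol %), chiral bis(oxazoline) L* (isopropylidene-bridged, 12 mol %), 4 (1.5 equiv), (EtO)3SiH (2 equiv), K3PO4·H2O (2 equiv), THF/DMA, 0 °C
Reagents that add atoms: acetyl bromide, CC(=O)Br
Why: The aldehyde and acetyl bromide first add to give racemic 5; a monovalent nickel bromide complex of L* then abstracts bromine from either enantiomer of 5 to give one planar α-acetoxyalkyl radical, while a divalent nickel hydride formed from (EtO)3SiH and phosphate inserts 1-dodecene in the anti-Markovnikov sense to a primary dodecylnickel species, and capture of the radical gives a trivalent dialkylnickel intermediate that reductively eliminates the C2–C3 bond. The closest known reaction type is the nickel hydride-catalysed enantioconvergent hydroalkylation of olefins with racemic α-halo electrophiles, in its four-component form where a 1-bromoalkyl ester is made in the flask from an aldehyde and an acyl bromide. No ring is closed. The C2 stereocentre is set under catalyst control by the chiral ligand on nickel during radical capture and reductive elimination, and both enantiomers of 5 converge on it. The step needs enantioselection between two methylene substituents, which the acetate carbonyl on the C2 oxygen secures by binding nickel, so the catalyst tells O from C and not CH2Ar from CH2-alkyl. It also needs linear regioselectivity, secured by the unbranched monosubstituted alkene, and chemoselectivity, secured by converting all aldehyde into 5 before the silane is added and by the inertness of the aryl acetate to this catalyst at 0 °C.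

**Step 4**
Reactants: 6 (2S)-1-(3-acetoxyphenyl)tetradecan-2-yl acetate
Product: 7 3-[(2S)-2-hydroxytetradecyl]phenol
Conditions: K2CO3 (0.5 equiv), MeOH, rt; aq NH4Cl work-up
Reagents that add atoms: none
Why: Base-catalysed transesterification (methanolysis) cleaves both acetates at the acyl carbon, so the C2–O bond and its configuration are untouched.

**Step 5**
Reactants: 7 3-[(2S)-2-hydroxytetradecyl]phenol
Product: 8 3-[(2S)-2-hydroxytetradecyl]phenyl acetate
Conditions: Ac2O (1.05 equiv), aq NaOH (1.1 equiv), THF/H2O, 0 °C, 15 min
Reagents that add atoms: acetic anhydride, CC(=O)OC(C)=O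
Why: Schotten–Baumann acetylation again selects the phenoxide over the hindered neutral secondary alcohol, and because the ring carries only one oxygen at this stage the monoacetate is the only possible phenol ester.

**Step 6**
Reactants: 8 3-[(2S)-2-hydroxytetradecyl]phenyl acetate
Product: 11 3-hydroxy-5-[(2S)-2-hydroxytetradecyl]phenyl acetate, via O-boryl ether 9 (not isolated), via aryl boronate 10 (not isolated)
Conditions: HBpin (3 equiv), [Ir(OMe)(cod)]2 (1.5 mol %), dtbpy (3 mol %), THF, rt to 60 °C; then KHSO5 (Oxone, 1.1 equiv), acetone/H2O, rt, 10 min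
Reagents that add atoms: pinacolborane, [H]B1OC(C)(C)C(C)(C)O1 (boron of 9 and 10); potassium peroxymonosulfate, the active salt of Oxone, [K+].[O-]S(=O)(=O)OO (the new phenol oxygen)
Why: Iridium-catalysed aromatic C–H borylation is sterically controlled and, once the carbinol is masked in the flask as its O–Bpin ether, should go to the only ring C–H without an ortho substituent (C5), after which peroxymonosulfate oxidation of the aryl boronate (boron-to-oxygen aryl shift) gives the phenol and aqueous work-up frees the carbinol without touching the stereocentre.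

**Compound list**

1 | 2-(3-hydroxyphenyl)ethanol | OCCc1cccc(O)c1 | starting material
2 | 3-(2-hydroxyethyl)phenyl acetate | CC(=O)Oc1cccc(CCO)c1 | intermediate
3 | 3-(2-oxoethyl)phenyl acetate | CC(=O)Oc1cccc(CC=O)c1 | intermediate
4 | 1-dodecene | C=CCCCCCCCCCC | starting material
5 | 2-(3-acetoxyphenyl)-1-bromoethyl acetate (racemic, not isolated) | CC(=O)OC(Br)Cc1cccc(OC(C)=O)c1 | intermediate
6 | (2S)-1-(3-acetoxyphenyl)tetradecan-2-yl acetate | CCCCCCCCCCCC[C@H](OC(C)=O)Cc1cccc(OC(C)=O)c1 | intermediate
7 | 3-[(2S)-2-hydroxytetradecyl]phenol | CCCCCCCCCCCC[C@H](O)Cc1cccc(O)c1 | intermediate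
8 | 3-[(2S)-2-hydroxytetradecyl]phenyl acetate | CCCCCCCCCCCC[C@H](O)Cc1cccc(OC(C)=O)c1 | intermediate
9 | 3-[(2S)-2-(4,4,5,5-tetramethyl-1,3,2-dioxaborolan-2-yloxy)tetradecyl]phenyl acetate (not isolated) | CCCCCCCCCCCC[C@H](OB1OC(C)(C)C(C)(C)O1)Cc1cccc(OC(C)=O)c1 | intermediate
10 | 3-(4,4,5,5-tetramethyl-1,3,2-dioxaborolan-2-yl)-5-[(2S)-2-(4,4,5,5-tetramethyl-1,3,2-dioxaborolan-2-yloxy)tetradecyl]phenyl acetate (not isolated) | CCCCCCCCCCCC[C@H](OB1OC(C)(C)C(C)(C)O1)Cc1cc(OC(C)=O)cc(c1)B1OC(C)(C)C(C)(C)O1 | intermediate
11 | 3-hydroxy-5-[(2S)-2-hydroxytetradecyl]phenyl acetate | CCCCCCCCCCCC[C@H](O)Cc1cc(O)cc(OC(C)=O)c1 | target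

**Total step count:** 6. **Longest linear sequence:** 6 steps (1 to 11); 1-dodecene 4 enters in step 3.

**Steps most likely to fail**

Step 3 (key step). The benzylic 1-bromoalkyl acetate may lose HBr, or the dialkylnickel intermediate may undergo β-hydride elimination, both leading to the conjugated enol acetate. The nickel hydride may also reduce the C–Br bond, or the enantioselectivity may be too low for this arylacetaldehyde-derived electrophile. Partial loss of the aryl acetyl group under the phosphate base would not matter, since step 4 removes it anyway. The fallback sets out from 3 and returns to the route at 8, forming the same C2–C3 bond by catalytic asymmetric alkynylation. 1-Dodecyne, Me2Zn, ProPhenol ligand (the enantiomer that gives the R carbinol) and triphenylphosphine oxide in toluene at 0 °C should give 3-[(2R)-2-hydroxytetradec-3-yn-1-yl]phenyl acetate F1. The descriptor is R only because the alkynyl group outranks the benzylic CH2; the spatial arrangement is that of 8. Hydrogenation (H2, Pd/C, EtOAc) then saturates the triple bond and gives 8 directly, so steps 4 and 5 are not needed on this path.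

Step 6. O-borylation of the carbinol may be incomplete and the free alcohol may slow the iridium catalyst. The aryl acetate may be partly reduced by the borane, or the electron-rich phenol may be over-oxidised by peroxymonosulfate. The fallback sets out from 8 and returns at 11, replacing the one-flask unprotected sequence by a protected, stepwise one with an isolated boronate.
- TESCl and imidazole in CH2Cl2 should give 3-[(2S)-2-(triethylsilyloxy)tetradecyl]phenyl acetate F2.
- Borylation with B2pin2, [Ir(OMe)(cod)]2 and dtbpy in MTBE at 60 °C should give, after chromatography, 3-(4,4,5,5-tetramethyl-1,3,2-dioxaborolan-2-yl)-5-[(2S)-2-(triethylsilyloxy)tetradecyl]phenyl acetate F3.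
- Neutral oxidation with N-methylmorpholine N-oxide in THF at rt should give 3-hydroxy-5-[(2S)-2-(triethylsilyloxy)tetradecyl]phenyl acetate F4.
- AcOH/THF/H2O at rt removes the silyl group and should give 11.

Step 5. Acetylation may compete at the carbinol oxygen, or aqueous hydroxide may hydrolyse the newly formed aryl acetate, since the long-chain substrate is poorly soluble in the aqueous phase. The fallback sets out from 7 and returns at 8, replacing chemoselectivity by protecting-group control.
- TBSCl (2.5 equiv) and imidazole in DMF should give tert-butyl{3-[(2S)-2-(tert-butyldimethylsilyloxy)tetradecyl]phenoxy}dimethylsilane F5.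
- K2CO3 in MeOH at rt cleaves only the aryl silyl ether and should give 3-[(2S)-2-(tert-butyldimethylsilyloxy)tetradecyl]phenol F6.
- Ac2O, pyridine and catalytic DMAP should give 3-[(2S)-2-(tert-butyldimethylsilyloxy)tetradecyl]phenyl acetate F7.
- HF·pyridine in THF at 0 °C removes the secondary silyl ether without touching the aryl acetate and should give 8.

**Further compounds**

F1 | step 3 | 3-[(2R)-2-hydroxytetradec-3-yn-1-yl]phenyl acetate | CCCCCCCCCCC#C[C@H](O)Cc1cccc(OC(C)=O)c1
F2 | step 6 | 3-[(2S)-2-(triethylsilyloxy)tetradecyl]phenyl acetate | CCCCCCCCCCCC[C@H](O[Si](CC)(CC)CC)Cc1cccc(OC(C)=O)c1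
F3 | step 6 | 3-(4,4,5,5-tetramethyl-1,3,2-dioxaborolan-2-yl)-5-[(2S)-2-(triethylsilyloxy)tetradecyl]phenyl acetate | CCCCCCCCCCCC[C@H](O[Si](CC)(CC)CC)Cc1cc(OC(C)=O)cc(c1)B1OC(C)(C)C(C)(C)O1
F4 | step 6 | 3-hydroxy-5-[(2S)-2-(triethylsilyloxy)tetradecyl]phenyl acetate | CCCCCCCCCCCC[C@H](O[Si](CC)(CC)CC)Cc1cc(O)cc(OC(C)=O)c1
F5 | step 5 | tert-butyl{3-[(2S)-2-(tert-butyldimethylsilyloxy)tetradecyl]phenoxy}dimethylsilane | CCCCCCCCCCCC[C@H](O[Si](C)(C)C(C)(C)C)Cc1cccc(O[Si](C)(C)C(C)(C)C)c1
F6 | step 5 | 3-[(2S)-2-(tert-butyldimethylsilyloxy)tetradecyl]phenol | CCCCCCCCCCCC[C@H](O[Si](C)(C)C(C)(C)C)Cc1cccc(O)c1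
F7 | step 5 | 3-[(2S)-2-(tert-butyldimethylsilyloxy)tetradecyl]phenyl acetate | CCCCCCCCCCCC[C@H](O[Si](C)(C)C(C)(C)C)Cc1cccc(OC(C)=O)c1
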